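I need no rate constant to ask what would have to be true for G to outlast Q at the end of a flask, because two balances answer that. I take each Q as holding one G and two J, and I assume that whatever leaves unread holds one G per J. Dawn suggests this: from 3.00 d to 8.00 d its L falls from 5.6% to 3.0% while Q moves from 12.2% to 13.2%, so some L seems to leave without becoming Q and to take its G along. By 8.00 d, 12.9% of J, reckoned on the G charged, is missing from Q and L.

| flask | G | J | remark | time |
|---|---|---|---|---|
| dawn | 0.022 M | 0.0093 M | run made earlier |  |
| spring | 0.022 M | 0.024 M | run made earlier |  |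
| autumn | 0.022 M | 0.053 M | run made earlier |  |
| delta | 0.022 M | 0.0220 M |  | 10 d |
| eta | 0.022 M | 0.0550 M |  | 10 d |
| epsilon | 0.022 M | 0.0110 M |  | 10 d |

| run | time / d | Q / % | L / % |
|---|---|---|---|
| dawn | 0.625 | 3.3 | 9.2 |
| dawn | 1.67 | 6.1 | 9.9 |
| dawn | 3.00 | 12.2 | 5.6 |
| dawn | 5.00 | 10.0 | 5.6 |
| dawn | 8.00 | 13.2 | 3.0 |
| spring | 1.25 | 24.8 | 10.4 |
| spring | 3.00 | 37.5 | 6.4 |
| spring | 4.00 | 39.7 | 6.4 |
| spring | 6.00 | 41.3 | 4.7 |
| spring | 8.00 | 47.0 | 3.0 |
| autumn | 1.25 | 56.9 | 6.1 |
| autumn | 3.00 | 76.9 | 2.6 |
| autumn | 4.00 | 82.4 | 1.7 |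
| autumn | 6.00 | 87.6 | 2.1 |
| autumn | 8.00 | 90.1 | 2.1 |

(readings scatter by 1 percentage point)

- which of these holds the largest part of the G at the end of delta (Q / L / G)
- which of these holds the largest part of the G at the end of eta (Q / L / G)
- which of these holds the largest part of the G at the end of epsilon (Q / L / G)
- how much Q is there at the end of eta, in percent of the G charged

- a reading or a percentage of L counts all its forms, free or not

G charged = [G] + [L] + [Q] + [unread]

J charged = [J] + [L] + 2[Q] + [unread]

Subtracting:

[G] − [Q] = G charged − J charged + [J]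

So the crossing charge, the J charge at which G and Q tie once J is used up, equals the G charge: 0.0220 M. Delta, with 0.0220 M of J, stands on it, so I commit to no more than a tie: J left over tips delta to G, and any unread product holding more G than J tips it to Q. Epsilon lies below the crossing, with G ahead by about 50.0% of the charge, and eta lies above it, so I call G for epsilon and Q for eta.

The forecast says G for delta, Q for eta and G for epsilon, with 94% of Q in eta, and it calls the missing J “lost to a scavenger, not a first-order decay”.

The flask gives Q for delta (39.5% against 35.1% of G), Q for eta with 92.9%, and G for epsilon.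

    G + L → E (k = 1.00 × 10⁻⁴ M⁻¹ s⁻¹)
    G + J → L (k = 3.00 × 10⁻⁴ M⁻¹ s⁻¹)
    X ⇌ L, rate k3*(cs3 - [L]) while solid is left; crystals form when [L] > cs3 (solubility = 5.40 mM, k = 1.60 × 10⁻⁴ s⁻¹)
    L ⇌ Z (K = 2.50, k = 4.10 × 10⁻⁶ s⁻¹)
    J + L → Q (k = 0.00160 M⁻¹ s⁻¹)

The main reason that L goes on to Q is the difference between the rate constants of G + J → L and J + L → Q: with the two alike, Q at the end of eta falls from 92.9% to 74.9%. E holds two G to one J, and taking the step from G and L to E away turns the answer for delta, though it is a part of the story in eta, where Q goes from 92.9% with the step to 95.4% without it. In delta, Q leads G by 4.4 percentage points, while half of E less the J left, the limiting reagent at 1.18% of its charge, comes to 4.4 points. A neighbour of eta charged with 0.014 M of J has a gap of 36.4%, half of its E takes off 6.80%, and G ends ahead of Q by 30 points.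

The runs stem from a simulated flask from invented constants, noise included.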